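The earlier runs and the new flask were generated by integration with made-up constants.

Slowness is what these runs show first: at 40.0 min the blue run still holds 85 % of its substrate.

| setting | grey | ochre | blue | flask |
|---|---|---|---|---|
| substrate | 17 mM | 17 mM | 8.5 mM | 17 mM |
| reagent in the second phase | 0.35 equiv | 0.52 equiv | 0.70 equiv | 0.700 equiv |
| remark | run made earlier | run made earlier | run made earlier |  |
| time |  |  |  | 50 min |
| volume of the second phase over the first |  |  |  | 0.25 |

| run | time / min | target / % | substrate / % |
|---|---|---|---|
| grey | 2.00 | 2 | 101 |
| grey | 6.00 | 3 | 101 |
| grey | 12.0 | 4 | 98 |
| grey | 15.0 | 1 | 95 |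
| grey | 25.0 | 2 | 91 |
| grey | 30.0 | 3 | 92 |
| grey | 40.0 | 7 | 88 |
| ochre | 3.00 | 0 | 101 |
| ochre | 5.00 | 0 | 97 |
| ochre | 8.00 | 0 | 98 |
| ochre | 12.0 | 1 | 97 |
| ochre | 15.0 | 2 | 95 |
| ochre | 25.0 | 3 | 88 |
| ochre | 40.0 | 8 | 79 |
| blue | 3.00 | 1 | 102 |
| blue | 6.00 | 0 | 99 |
| blue | 12.0 | 2 | 95 |
| blue | 20.0 | 2 | 94 |
| blue | 40.0 | 6 | 85 |

(each reading ± 1.5 percentage points)

- a species is counted by the substrate in it: one side product counts as two
- amounts and yields of target count product in the second phase too
- in the second phase: reagent in the second phase, product in the second phase; everything else is in the first
- charges count per volume of the first phase; a concentration in a rate is the amount of a species over the volume of its own phase; every rate counts per litre of the first phase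
- the numbers in the tables scatter with a standard deviation of 1.5 percentage points
- candidate steps: reagent in the reaction phase <-> reagent in the second phase; substrate + reagent in the reaction phase <-> target; target <-> product in the second phase; target -> decomposed product; substrate + target -> side product
- the earlier runs hold the two phases in the same ratio of volumes as the flask asked about

- the target and product in the second phase together standing at 50 min, as a percentage of the substrate charged
- part of the substrate charged that has reacted at 50 min

We start with the balance of the limiting reagent, the reagent in the second phase. The flask is charged with 11.9 mM of it, less than its 17 mM of substrate, and by the candidate steps each substrate lost takes at most one reagent. The blue run looks nearly the same, with 0.70 equiv, but its reagent charge is 5.95 mM. We treat the loss as pseudo-first-order in substrate, with the rate proportional to the reagent charged. The logarithm of substrate charged over substrate left, divided by reagent charged and by time, is then 0.683 L mol⁻¹ min⁻¹ in the blue run. This loss constant is a reading and carries that reading's scatter.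

The flask has twice the blue run's reagent and runs for 50 min instead of 40.0 min, so its exponent is 0.406 against 0.163 in the blue run. We reckon 33.4 % reacted in the flask. That is 5.68 mM of substrate, less than the reagent charged, so in our reckoning the flask ends where its slowness leaves it, short of what its charge allows.

The forecast gives 12 % (8 % to 17 %) for target and product in the second phase together and 33 % (26 % to 41 %) reacted, noting: “The early points show a slight lag, perhaps from slow reagent transfer.”

The flask gives 31.4 % reacted and 7.85 % of target and product in the second phase together, with 37.3 % of the reagent in the second phase, counted on its own charge, still standing there at 50.0 min.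

    reagent in the reaction phase ⇌ reagent in the second phase, rate k1*([reagent in the reaction phase] - [reagent in the second phase]/K1) per volume of the first phase (partition coefficient = 2.30, kL = 0.0150 min⁻¹)
    substrate + reagent in the reaction phase ⇌ target (K = 54.0 L mol⁻¹, k = 3.30 L mol⁻¹ min⁻¹)
    target ⇌ product in the second phase, rate k3*([target] - [product in the second phase]/K3) per volume of the first phase (partition coefficient = 2.20, kL = 0.0730 min⁻¹)
    target → decomposed product (k = 0.0560 min⁻¹)
    substrate + target → side product (k = 2.60 L mol⁻¹ min⁻¹)

Our reckoning of 33.4 % reacted stands 2 percentage points above the flask.

For the same flask read at 20 min, the loss constant gives 15.0 % reacted, more than the computed 10.6 %.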